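## The problem

Target 15 is a phenylcoumaran neolignan sulfate. It is a 2,3-dihydro-1-benzofuran whose ring A carries a methoxy group at C7 and a 3-(sulfooxy)propyl chain at C5; C2 bears the 4-hydroxy-3-methoxyphenyl ring B and C3 a hydroxymethyl group. Only one ring has to be made, the oxygen heterocycle fused to ring A, and it can be closed at O1–C2, C2–C3 or C3–C3a. C2 (S) and C3 (R) are adjacent and trans. C2 is benzylic and oxygen-bearing, so it can be set by an asymmetric C–O bond formation, and once set it can direct C3 because its aryl group keeps away from a new substituent on the neighbouring carbon; C3 can direct C2 only under equilibrating conditions. The hydrogen sulfate is acid-labile and makes every compound that carries it polar, so it must come late. The free 4-hydroxyl of ring B makes the O1–C2 bond ionisable and must stay masked to the end, and O1–C2 is also a benzylic ether that can be hydrogenolysed. Two primary alcohols have to be told apart, because only the propyl terminus is sulfated. The enabling feature is that C3 and its exocyclic CH2O carbon are the two carbons of a vinyl group on C2, while C3a is an arene carbon ortho to O1. A radical at C3a is therefore in a 1,5 relation to the internal alkene carbon, and ring closure there forms C3–C3a and leaves the unpaired electron on the exocyclic carbon, where the oxygen is needed.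

## Retrosynthesis

**15 from 14.** The last bonds broken are two benzylic C–O bonds of protecting groups in 14: the benzyl ether on the ring B phenol and the benzyl carbonate on the C3 hydroxymethyl group. Hydrogenolysis is neutral, removes both at once and leaves only volatile by-products, which suits a final compound that is a salt; an ester-based end game would expose the free 4-hydroxyphenyl dihydrobenzofuran to base. 14 is not simpler in skeleton, but it is a stable, fully protected sulfate. The forward step must cleave two unhindered benzyl–oxygen bonds and spare the cyclic O1–C2 bond and the sulfate.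

**14 from 13, 12 and 11.** The S–O bond of the sulfate is cut to give primary alcohol 13, then the silyl ether is restored (12), then the carbonate is removed (11). The key step dictates this order, because it delivers the C3 hydroxymethyl group free and the propanol silylated, the reverse of what the target needs. Capping the new hydroxyl as a benzyl carbonate instead of an acetate costs the same single step but lets it leave together with the ring B benzyl group, so four steps follow the key step instead of five. The forward steps must be orthogonal: acylation of a β-branched primary alcohol, buffered fluoride cleavage of the silyl ether with the carbonate intact, and sulfation of one primary alcohol.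

**11 from 9.** The C3–C3a bond and the C–O bond of the hydroxymethyl group are cut together. Forming O1–C2 last would need the ring B phenol free and would put C2 under equilibrium. Forming C2–C3 last would need a two-component annulation that sets both centres at once. Forming C3–C3a last lets C2 be made first by a catalytic asymmetric reaction of known scope and then used to control C3. A homolytic cut turns C3 and its CH2 into a vinyl group and C3a into an aryl iodide, which is ether 9. The precursor has one ring, one stereocentre and one hydroxyl fewer, and its other groups are inert to radicals. The forward step must give 5-exo closure of the aryl radical, trans selectivity from C2, and capture of the primary radical by oxygen (through hydroperoxide 10) before hydrogen transfer.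

**9 from 8 and 7.** The allylic C–O bond between C2 and the ring A oxygen is cut, giving lithium phenoxide 8 (from iodophenol 3) and the linear cinnamyl carbonate 7. This places the stereocentre under the control of an iridium–phosphoramidite catalyst, which joins aryloxides to the substituted terminus of cinnamyl carbonates. An SN2 displacement at this carbon, for example a Mitsunobu reaction, would pass through a benzylic, allylic centre carrying a 4-alkoxyaryl group and would lose configuration and regiochemistry. Both halves are achiral and each is two or three steps from catalogue compounds. The forward step must favour the branched over the linear ether, select one enantiotopic face, and tolerate an aryl iodide and a phenoxide with two ortho substituents.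

**3 from 2 and 1.** Removing the silyl group from 3 gives 2, and removing iodine gives 1. Iodinating before silylating uses the iodine twice: as the later radical precursor, and as a second ortho substituent that slows silylation of the phenol so the primary alcohol of 2 can be protected selectively. Compound 1 already holds ring A with its three-carbon chain.

**7 from 6, 5 and 4.** Carbonate 7 comes from allylic alcohol 6, this from enoate 5, and this from aldehyde 4 by a two-carbon olefination. The E geometry that the iridium catalyst requires of its substrate is set in the Wittig reaction.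

## Roads not taken

**Alternative 1:** oxa-cyclisation at the quinone-methide level.
- **Cut:** O1–C2. The precursor is the open-chain bisphenol A1, (2R)-2-(5-bromo-2-hydroxy-3-methoxyphenyl)-3-(4-hydroxy-3-methoxyphenyl)propyl acetate, whose only stereocentre is the future C3.
- **Key step:** Ag2O or DDQ oxidises the benzylic CH2 para to the ring B hydroxyl to the quinone-methide level, and the ring A phenol adds to that carbon (5-exo-trig) to give bromide A2.
- **Merits:** ring B needs no protecting group. Because the ring can reopen at the same oxidation level, the trans isomer can be reached under thermodynamic control. That is better than the chosen plan, which relies on kinetic control.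
- **Weak points:**
  - The stereocentre of A1 needs its own asymmetric synthesis of an acyclic 2,3-diarylpropanol.
  - Both phenols of A1 are oxidisable, so phenoxyl coupling competes with the slow benzylic oxidation of a simple 4-alkylguaiacol.
  - A2 carries bromine where the side chain belongs. Three carbons must still be attached by cross-coupling, with a free phenol present, before the two primary hydroxyls can be differentiated.
- **Comparison:** the chosen plan is shorter and convergent, has the side chain in place from the first step, and sets its first stereocentre catalytically.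

**Alternative 2:** (4+1) annulation.
- **Cut:** C2–C3 and O1–C2 together. The partners are sulfone A3, 2-[2-(benzyloxy)-1-(phenylsulfonyl)ethyl]-6-methoxy-4-[3-(triisopropylsilyloxy)propyl]phenol, and the chiral benzylic sulfonium salt A4, built on a trans-2,5-dimethylthiolane (the enantiomer that delivers the 2S,3R product).
- **Key step:** base triggers ortho-quinone-methide generation from A3 and ylide generation from A4. Carbon–carbon bond formation at the future C3 is followed by displacement of the sulfide by the phenoxide, giving dihydrobenzofuran A5.
- **Merits:** this is the most convergent road. Two bonds and both stereocentres are made in one step, the anti betaine leads to the trans ring, and the C3 oxygen is already benzylated. Its end game is three steps (desilylation, sulfation, one hydrogenolysis) against four in the chosen plan, and in that respect it is better.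
- **Weak points:**
  - The quinone-methide stage from A3 carries a CH2OBn group with hydrogens that can shift and aromatise the ring.
  - The well-behaved (4+1) precedents use aryl-substituted methides and carbonyl-stabilised ylides, not a semi-stabilised benzylic ylide whose enantiocontrol depends on ylide conformation and betaine reversibility.
  - The chiral sulfide is stoichiometric.
- **Comparison:** the chosen plan relies, for each stereocentre, on a reaction with close precedent on the same substitution pattern.

**Alternative 3:** ring contraction of a flavanone.
- **Cut:** C3–C3a, made by a 1,2-shift instead of a radical. The precursor is the (2S)-flavanone A6.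
- **Key step:** PhI(OAc)2 with H2SO4 in trimethyl orthoformate (a trivalent iodine oxidant) makes the ring A carbon migrate from C4 to C3 and gives the ring-contracted methyl ester A7, the (2S,3S) trans compound.
- **Merits:** C3 emerges at the ester oxidation level, so the trans relation can be corrected by epimerisation and the hydroxymethyl group follows by reduction. No halide is needed on ring A. In diastereocontrol this road is more secure than the chosen plan.
- **Weak points:**
  - A strongly acidic oxidising medium meets a silyl ether and an electron-rich, benzyl-protected ring B.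
  - The C2 stereocentre of A6 can be lost by acid-mediated retro-oxa-Michael ring opening, which the 4-alkoxyaryl group favours.
  - An electron-rich ring B can itself migrate from C2 to C3 in competition with ring A.
  - A6 needs an acylated ring A, an aldol condensation and an asymmetric ring closure.
  - After A7, a reduction and the same four-step end game remain.
- **Comparison:** the chosen plan forms the same bond under neutral conditions at or below room temperature, where C2 cannot ionise.

Key step: step 7

**Assumptions**
- The target is drawn as the hydrogen sulfate. Sulfates 14 and 15 are named and drawn in that acid form but are handled as sodium salts, and the acid form is set free only by a final cold pass through a sulfonic acid resin.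
- The (Sa,Sc,Sc) phosphoramidite is taken to be the antipode that delivers the (S)-ether 9, the same sense as for other heteroatom nucleophiles with cinnamyl carbonates. If the sense proves opposite, the (Ra,Rc,Rc) ligand is used and nothing else changes.
- Compounds 1 and 4 are catalogue chemicals.

## Steps

Step 1
Reactants: 1 4-(3-hydroxypropyl)-2-methoxyphenol (dihydroconiferyl alcohol)
Product: 2 4-(3-hydroxypropyl)-2-iodo-6-methoxyphenol
Conditions: I2 (1.05 equiv), NaHCO3, THF/H2O, 0 °C → rt
Reagents that add atoms: iodine, II
Why: Electrophilic aromatic iodination of a phenol; the hydroxyl directs to its only free ortho position because the para position carries the chain and the other ortho position the methoxy group, and the primary alcohol is inert.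

Step 2
Reactants: 2 4-(3-hydroxypropyl)-2-iodo-6-methoxyphenol
Product: 3 2-iodo-6-methoxy-4-[3-(triisopropylsilyloxy)propyl]phenol
Conditions: i-Pr3SiCl (1.05 equiv), imidazole, DMF, 0 °C → rt
Reagents that add atoms: chlorotriisopropylsilane, CC(C)[Si](Cl)(C(C)C)C(C)C
Why: Imidazole-promoted silylation; the bulky silyl chloride should take the unhindered primary alcohol, while the phenol, flanked by iodine and methoxy, reacts far more slowly.

Step 3
Reactants: 4 4-(benzyloxy)-3-methoxybenzaldehyde
Product: 5 ethyl (2E)-3-[4-(benzyloxy)-3-methoxyphenyl]prop-2-enoate
Conditions: Ph3P=CHCO2Et, toluene, 80 °C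
Reagents that add atoms: ethyl (triphenylphosphoranylidene)acetate, CCOC(=O)C=P(c1ccccc1)(c1ccccc1)c1ccccc1
Why: Wittig olefination with a stabilised ylide, which gives the E-enoate from aromatic aldehydes.

Step 4
Reactants: 5 ethyl (2E)-3-[4-(benzyloxy)-3-methoxyphenyl]prop-2-enoate
Product: 6 (2E)-3-[4-(benzyloxy)-3-methoxyphenyl]prop-2-en-1-ol
Conditions: i-Bu2AlH (2.2 equiv), CH2Cl2, −78 → 0 °C; aq. potassium sodium tartrate
Reagents that add atoms: none
Why: 1,2-Reduction of an enoate to the allylic alcohol by an aluminium hydride; the alkene geometry and the benzyl ether are untouched.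

Step 5
Reactants: 6 (2E)-3-[4-(benzyloxy)-3-methoxyphenyl]prop-2-en-1-ol
Product: 7 (2E)-3-[4-(benzyloxy)-3-methoxyphenyl]prop-2-en-1-yl methyl carbonate
Conditions: ClCO2Me, pyridine, CH2Cl2, 0 °C
Reagents that add atoms: methyl chloroformate, COC(=O)Cl
Why: Alkoxycarbonylation of a primary allylic alcohol; the basic medium keeps the electron-rich cinnamyl system from ionising.

Step 6
Reactants: 3 2-iodo-6-methoxy-4-[3-(triisopropylsilyloxy)propyl]phenol; 7 (2E)-3-[4-(benzyloxy)-3-methoxyphenyl]prop-2-en-1-yl methyl carbonate
Product: 9 1-(benzyloxy)-4-{(1S)-1-[2-iodo-6-methoxy-4-(3-(triisopropylsilyloxy)propyl)phenoxy]prop-2-en-1-yl}-2-methoxybenzene, via lithium phenoxide 8 (not isolated)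
Conditions: 3, LiN(SiMe3)2, THF, 0 °C; then 7, [Ir(cod)Cl]2 (2 mol %), (Sa,Sc,Sc)-(1,1′-binaphthalene-2,2′-diyl) N,N-bis(1-phenylethyl)phosphoramidite (4 mol %), THF, 50 °C; chromatography on Et3N-deactivated silica
Reagents that add atoms: none
Why: Iridium-catalysed asymmetric allylic etherification of a cinnamyl carbonate with a lithium aryloxide; the cyclometalated iridium–phosphoramidite complex ionises 7 and the phenoxide attacks the aryl-substituted allyl terminus anti to the metal, so the branched ether forms and the ligand fixes the new stereocentre as S; the aryl iodide should not add oxidatively to the monovalent iridium catalyst at this temperature.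

Step 7
Reactants: 9 1-(benzyloxy)-4-{(1S)-1-[2-iodo-6-methoxy-4-(3-(triisopropylsilyloxy)propyl)phenoxy]prop-2-en-1-yl}-2-methoxybenzene
Product: 11 {(2S,3R)-2-[4-(benzyloxy)-3-methoxyphenyl]-7-methoxy-5-[3-(triisopropylsilyloxy)propyl]-2,3-dihydro-1-benzofuran-3-yl}methanol, via primary hydroperoxide 10 (not isolated)
Conditions: Bu3SnH (3 equiv, added over 4 h), stream of dry air, toluene, 0 °C → rt
Reagents that add atoms: dioxygen (from air), O=O
Why: The stannyl radical abstracts iodine from 9 to give the σ-aryl radical at the future C3a, which adds to the internal vinyl carbon and forms C3–C3a; the exocyclic primary radical is captured by O2, the peroxyl radical takes hydrogen from Bu3SnH to give hydroperoxide 10 and a new stannyl radical, and 10 is reduced by further stannane to 11. The closest known reaction type is the tin hydride mediated aerobic cyclisation of 2-iodophenyl allyl ethers to 3-(hydroxymethyl)-2,3-dihydrobenzofurans, which is this reaction without the C2 aryl group. The dihydrofuran ring closes in the 5-exo-trig mode, and the 6-endo path to a chroman is disfavoured by the usual stereoelectronic preference of aryl radicals. The new stereocentre C3 is controlled by C2: in the envelope-like transition state the ring B aryl group lies pseudo-equatorial, away from the developing CH2 group, so the trans (2S,3R) isomer should predominate, and C2 itself is not touched. Three selectivities are needed: ring closure before the aryl radical is reduced or oxygenated (closure of 2-(allyloxy)phenyl radicals is far faster than either at these concentrations), oxygen capture before hydrogen transfer to the primary radical (secured by slow addition of the stannane into air-saturated solvent), and trans over cis (helped by the low temperature). The hydrogen on C2 stands in a 1,4 relation to the radical centre and cannot be transferred through a favourable transition state. The benzyl ether, the silyl ether and the electron-rich arenes should be inert to stannyl and peroxyl radicals under these conditions.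

Step 8
Reactants: 11 {(2S,3R)-2-[4-(benzyloxy)-3-methoxyphenyl]-7-methoxy-5-[3-(triisopropylsilyloxy)propyl]-2,3-dihydro-1-benzofuran-3-yl}methanol
Product: 12 benzyl {(2S,3R)-2-[4-(benzyloxy)-3-methoxyphenyl]-7-methoxy-5-[3-(triisopropylsilyloxy)propyl]-2,3-dihydro-1-benzofuran-3-yl}methyl carbonate
Conditions: BnOCOCl, pyridine, DMAP (cat.), CH2Cl2, 0 °C
Reagents that add atoms: benzyl chloroformate, O=C(Cl)OCc1ccccc1
Why: Alkoxycarbonylation of the only free hydroxyl; the benzyl carbonate is stable to fluoride and to sulfation and is later lost by hydrogenolysis together with the phenol benzyl ether.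

Step 9
Reactants: 12 benzyl {(2S,3R)-2-[4-(benzyloxy)-3-methoxyphenyl]-7-methoxy-5-[3-(triisopropylsilyloxy)propyl]-2,3-dihydro-1-benzofuran-3-yl}methyl carbonate
Product: 13 benzyl {(2S,3R)-2-[4-(benzyloxy)-3-methoxyphenyl]-5-(3-hydroxypropyl)-7-methoxy-2,3-dihydro-1-benzofuran-3-yl}methyl carbonate
Conditions: Bu4NF, AcOH (1:1), THF, rt
Reagents that add atoms: none
Why: Fluoride-mediated desilylation; buffering with acetic acid keeps the medium from becoming basic, so the carbonate should neither migrate nor exchange.

Step 10
Reactants: 13 benzyl {(2S,3R)-2-[4-(benzyloxy)-3-methoxyphenyl]-5-(3-hydroxypropyl)-7-methoxy-2,3-dihydro-1-benzofuran-3-yl}methyl carbonate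
Product: 14 3-[(2S,3R)-2-[4-(benzyloxy)-3-methoxyphenyl]-3-{[(benzyloxycarbonyl)oxy]methyl}-7-methoxy-2,3-dihydro-1-benzofuran-5-yl]propyl hydrogen sulfate
Conditions: SO3·pyridine, DMF, rt; then exchange to the sodium salt on a Na+-form cation-exchange resin
Reagents that add atoms: sulfur trioxide–pyridine complex, O=S(=O)([O-])[n+]1ccccc1
Why: O-Sulfation of a primary alcohol with an amine–SO3 complex; it is the only hydroxyl in the molecule, and exchange to the sodium salt removes pyridine, which would slow the hydrogenolysis that follows.

Step 11
Reactants: 14 3-[(2S,3R)-2-[4-(benzyloxy)-3-methoxyphenyl]-3-{[(benzyloxycarbonyl)oxy]methyl}-7-methoxy-2,3-dihydro-1-benzofuran-5-yl]propyl hydrogen sulfate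
Product: 15 3-[(2S,3R)-2-(4-hydroxy-3-methoxyphenyl)-3-(hydroxymethyl)-7-methoxy-2,3-dihydro-1-benzofuran-5-yl]propyl hydrogen sulfate
Conditions: H2 (1 atm), 10% Pd/C, MeOH, rt; then sulfonic acid resin (H+ form), H2O, 0 °C, freeze-drying
Reagents that add atoms: none
Why: Heterogeneous hydrogenolysis of benzylic C–O bonds; the aryl benzyl ether and the benzyl carbonate (which then loses CO2) cleave readily at 1 atm, the cyclic secondary O1–C2 bond is much slower for steric reasons, the sulfate salt is not reducible, and no stereocentre is touched.

## Compound list

1 | 4-(3-hydroxypropyl)-2-methoxyphenol (dihydroconiferyl alcohol) | COc1cc(CCCO)ccc1O | starting material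
2 | 4-(3-hydroxypropyl)-2-iodo-6-methoxyphenol | COc1cc(CCCO)cc(I)c1O | intermediate
3 | 2-iodo-6-methoxy-4-[3-(triisopropylsilyloxy)propyl]phenol | COc1cc(CCCO[Si](C(C)C)(C(C)C)C(C)C)cc(I)c1O | intermediate
4 | 4-(benzyloxy)-3-methoxybenzaldehyde | COc1cc(C=O)ccc1OCc1ccccc1 | starting material
5 | ethyl (2E)-3-[4-(benzyloxy)-3-methoxyphenyl]prop-2-enoate | CCOC(=O)/C=C/c1ccc(OCc2ccccc2)c(OC)c1 | intermediate
6 | (2E)-3-[4-(benzyloxy)-3-methoxyphenyl]prop-2-en-1-ol | COc1cc(/C=C/CO)ccc1OCc1ccccc1 | intermediate
7 | (2E)-3-[4-(benzyloxy)-3-methoxyphenyl]prop-2-en-1-yl methyl carbonate | COC(=O)OC/C=C/c1ccc(OCc2ccccc2)c(OC)c1 | intermediate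
8 | lithium 2-iodo-6-methoxy-4-[3-(triisopropylsilyloxy)propyl]phenolate | [Li+].COc1cc(CCCO[Si](C(C)C)(C(C)C)C(C)C)cc(I)c1[O-] | intermediate (not isolated)
9 | 1-(benzyloxy)-4-{(1S)-1-[2-iodo-6-methoxy-4-(3-(triisopropylsilyloxy)propyl)phenoxy]prop-2-en-1-yl}-2-methoxybenzene | COc1cc([C@H](C=C)Oc2c(OC)cc(CCCO[Si](C(C)C)(C(C)C)C(C)C)cc2I)ccc1OCc1ccccc1 | intermediate (precursor of the key step)
10 | (2S,3R)-2-[4-(benzyloxy)-3-methoxyphenyl]-3-(hydroperoxymethyl)-7-methoxy-5-[3-(triisopropylsilyloxy)propyl]-2,3-dihydro-1-benzofuran | COc1cc([C@H]2Oc3c(OC)cc(CCCO[Si](C(C)C)(C(C)C)C(C)C)cc3[C@@H]2COO)ccc1OCc1ccccc1 | intermediate (not isolated)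
11 | {(2S,3R)-2-[4-(benzyloxy)-3-methoxyphenyl]-7-methoxy-5-[3-(triisopropylsilyloxy)propyl]-2,3-dihydro-1-benzofuran-3-yl}methanol | COc1cc([C@H]2Oc3c(OC)cc(CCCO[Si](C(C)C)(C(C)C)C(C)C)cc3[C@@H]2CO)ccc1OCc1ccccc1 | intermediate (product of the key step)
12 | benzyl {(2S,3R)-2-[4-(benzyloxy)-3-methoxyphenyl]-7-methoxy-5-[3-(triisopropylsilyloxy)propyl]-2,3-dihydro-1-benzofuran-3-yl}methyl carbonate | COc1cc([C@H]2Oc3c(OC)cc(CCCO[Si](C(C)C)(C(C)C)C(C)C)cc3[C@@H]2COC(=O)OCc2ccccc2)ccc1OCc1ccccc1 | intermediate
13 | benzyl {(2S,3R)-2-[4-(benzyloxy)-3-methoxyphenyl]-5-(3-hydroxypropyl)-7-methoxy-2,3-dihydro-1-benzofuran-3-yl}methyl carbonate | COc1cc([C@H]2Oc3c(OC)cc(CCCO)cc3[C@@H]2COC(=O)OCc2ccccc2)ccc1OCc1ccccc1 | intermediate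
14 | 3-[(2S,3R)-2-[4-(benzyloxy)-3-methoxyphenyl]-3-{[(benzyloxycarbonyl)oxy]methyl}-7-methoxy-2,3-dihydro-1-benzofuran-5-yl]propyl hydrogen sulfate | COc1cc([C@H]2Oc3c(OC)cc(CCCOS(=O)(=O)O)cc3[C@@H]2COC(=O)OCc2ccccc2)ccc1OCc1ccccc1 | intermediate
15 | 3-[(2S,3R)-2-(4-hydroxy-3-methoxyphenyl)-3-(hydroxymethyl)-7-methoxy-2,3-dihydro-1-benzofuran-5-yl]propyl hydrogen sulfate | COc1cc([C@H]2Oc3c(OC)cc(CCCOS(=O)(=O)O)cc3[C@@H]2CO)ccc1O | target

## Step count and least certain steps

Total step count: 11. Longest linear sequence: 9 steps (4 to 15 through steps 3 to 11). The ring A branch (steps 1 and 2) joins at step 6.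

**Step 7 (key step).**
- What may go wrong: hydrogen transfer from the stannane to the primary radical before oxygen capture, which is the likeliest failure if the stannane concentration rises or the solution is starved of air.
- Also possible: insufficient facial discrimination in the ring closure, because C3 is set under kinetic control by a single neighbouring centre, and slow autoxidation at the doubly activated C2–H of 9.
- Fallback: trap the radical with a persistent nitroxide instead of air. Starting from 9, Bu3SnH and TEMPO in benzene at 60 °C should give the 2,2,6,6-tetramethylpiperidin-1-yl ether of 11, F1, in which the primary radical has coupled with the nitroxide at near diffusion rate. Reductive N–O cleavage with Zn in AcOH/THF/H2O at rt to 40 °C, which the triisopropylsilyl ether should survive, returns to the route at 11.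
- A minor cis isomer, if formed by either procedure, would be removed by chromatography at 11 or 12.

**Step 6.**
- What may go wrong: slow attack of the doubly ortho-substituted phenoxide on the allyl–iridium intermediate.
- Also possible: erosion of the branched-to-linear ratio and of the enantiomeric purity by re-ionisation of the product. The iodophenoxide is a good leaving group, and the 4-alkoxyaryl group stabilises the allyl cation.
- Fallback: separate the making of the stereocentre from the making of the ether.
  - Starting from 4, CH2=CHMgBr should give racemic 1-[4-(benzyloxy)-3-methoxyphenyl]prop-2-en-1-ol F2.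
  - Acylation with vinyl acetate catalysed by Candida antarctica lipase B is expected, by the usual size rule for secondary alcohols, to leave the (S)-alcohol F3 and convert the antipode into the (R)-acetate F4, which is separated.
  - F3 is converted with ClCO2Me and pyridine into the branched (S)-methyl carbonate F5.
  - Stereospecific etherification of F5 with phenoxide 8, catalysed by RhCl(PPh3)3 modified with P(OMe)3 (THF, 0 °C to rt), a reaction type developed for ortho-disubstituted aryloxides that proceeds with net retention, returns to the route at 9.

**Step 11.**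
- What may go wrong: slow debenzylation of the salt-like substrate, so that long exposure brings reductive cleavage of the benzylic O1–C2 bond.
- Also possible: solvolytic loss of the sulfate when the acid form is liberated.
- Fallback: debenzylate before sulfur is introduced and finish with base.
  - Starting from 11, hydrogenolysis (H2, Pd/C, EtOAc) of the neutral compound should give the phenol F6.
  - Ac2O and pyridine give the diacetate F7.
  - HF·pyridine in THF removes the silyl group to give alcohol F8.
  - SO3·pyridine gives the sulfated diacetate F9.
  - Brief methanolysis with K2CO3 in MeOH at 0 °C removes both acetates and returns to the route at 15.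

## Further compounds

F1 | step 7 | 1-({(2S,3R)-2-[4-(benzyloxy)-3-methoxyphenyl]-7-methoxy-5-[3-(triisopropylsilyloxy)propyl]-2,3-dihydro-1-benzofuran-3-yl}methoxy)-2,2,6,6-tetramethylpiperidine | COc1cc([C@H]2Oc3c(OC)cc(CCCO[Si](C(C)C)(C(C)C)C(C)C)cc3[C@@H]2CON4C(C)(C)CCCC4(C)C)ccc1OCc1ccccc1
F2 | step 6 | rac-1-[4-(benzyloxy)-3-methoxyphenyl]prop-2-en-1-ol | COc1cc(C(O)C=C)ccc1OCc1ccccc1
F3 | step 6 | (1S)-1-[4-(benzyloxy)-3-methoxyphenyl]prop-2-en-1-ol | COc1cc([C@H](C=C)O)ccc1OCc1ccccc1
F4 | step 6 | (1R)-1-[4-(benzyloxy)-3-methoxyphenyl]prop-2-en-1-yl acetate | COc1cc([C@@H](C=C)OC(C)=O)ccc1OCc1ccccc1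
F5 | step 6 | (1S)-1-[4-(benzyloxy)-3-methoxyphenyl]prop-2-en-1-yl methyl carbonate | COc1cc([C@H](C=C)OC(=O)OC)ccc1OCc1ccccc1
F6 | step 11 | 4-{(2S,3R)-3-(hydroxymethyl)-7-methoxy-5-[3-(triisopropylsilyloxy)propyl]-2,3-dihydro-1-benzofuran-2-yl}-2-methoxyphenol | COc1cc([C@H]2Oc3c(OC)cc(CCCO[Si](C(C)C)(C(C)C)C(C)C)cc3[C@@H]2CO)ccc1O
F7 | step 11 | 4-{(2S,3R)-3-(acetoxymethyl)-7-methoxy-5-[3-(triisopropylsilyloxy)propyl]-2,3-dihydro-1-benzofuran-2-yl}-2-methoxyphenyl acetate | COc1cc([C@H]2Oc3c(OC)cc(CCCO[Si](C(C)C)(C(C)C)C(C)C)cc3[C@@H]2COC(C)=O)ccc1OC(C)=O
F8 | step 11 | 4-[(2S,3R)-3-(acetoxymethyl)-5-(3-hydroxypropyl)-7-methoxy-2,3-dihydro-1-benzofuran-2-yl]-2-methoxyphenyl acetate | COc1cc([C@H]2Oc3c(OC)cc(CCCO)cc3[C@@H]2COC(C)=O)ccc1OC(C)=O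
F9 | step 11 | 3-[(2S,3R)-3-(acetoxymethyl)-2-(4-acetoxy-3-methoxyphenyl)-7-methoxy-2,3-dihydro-1-benzofuran-5-yl]propyl hydrogen sulfate | COc1cc([C@H]2Oc3c(OC)cc(CCCOS(=O)(=O)O)cc3[C@@H]2COC(C)=O)ccc1OC(C)=O
A1 | alternative 1 | (2R)-2-(5-bromo-2-hydroxy-3-methoxyphenyl)-3-(4-hydroxy-3-methoxyphenyl)propyl acetate | COc1cc(Br)cc([C@@H](Cc2ccc(O)c(OC)c2)COC(C)=O)c1O
A2 | alternative 1 | [(2S,3R)-5-bromo-2-(4-hydroxy-3-methoxyphenyl)-7-methoxy-2,3-dihydro-1-benzofuran-3-yl]methyl acetate | COc1cc([C@H]2Oc3c(OC)cc(Br)cc3[C@@H]2COC(C)=O)ccc1O
A3 | alternative 2 | 2-[2-(benzyloxy)-1-(phenylsulfonyl)ethyl]-6-methoxy-4-[3-(triisopropylsilyloxy)propyl]phenol | COc1cc(CCCO[Si](C(C)C)(C(C)C)C(C)C)cc(C(COCc2ccccc2)S(=O)(=O)c2ccccc2)c1O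
A4 | alternative 2 | trans-1-[4-(benzyloxy)-3-methoxybenzyl]-2,5-dimethylthiolan-1-ium trifluoromethanesulfonate (one enantiomer, drawn without its configuration) | COc1cc(C[S+]2C(C)CCC2C)ccc1OCc1ccccc1.[O-]S(=O)(=O)C(F)(F)F
A5 | alternative 2 | (2S,3R)-3-[(benzyloxy)methyl]-2-[4-(benzyloxy)-3-methoxyphenyl]-7-methoxy-5-[3-(triisopropylsilyloxy)propyl]-2,3-dihydro-1-benzofuran | COc1cc([C@H]2Oc3c(OC)cc(CCCO[Si](C(C)C)(C(C)C)C(C)C)cc3[C@@H]2COCc2ccccc2)ccc1OCc1ccccc1
A6 | alternative 3 | (2S)-2-[4-(benzyloxy)-3-methoxyphenyl]-8-methoxy-6-[3-(triisopropylsilyloxy)propyl]-2,3-dihydro-4H-chromen-4-one | COc1cc([C@@H]2CC(=O)c3cc(CCCO[Si](C(C)C)(C(C)C)C(C)C)cc(OC)c3O2)ccc1OCc1ccccc1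
A7 | alternative 3 | methyl (2S,3S)-2-[4-(benzyloxy)-3-methoxyphenyl]-7-methoxy-5-[3-(triisopropylsilyloxy)propyl]-2,3-dihydro-1-benzofuran-3-carboxylate | COc1cc([C@H]2Oc3c(OC)cc(CCCO[Si](C(C)C)(C(C)C)C(C)C)cc3[C@@H]2C(=O)OC)ccc1OCc1ccccc1
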